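Numbering (eremophilane): ring A = C1–C5 + C10, ring B = C5–C10; C3 carries the angelate, C4 and C5 the methyls, C8 is the ketone, C11 the side-chain CH.
Retrosynthesis: cut (1) the angelate ester at O3; (2) together the enone bond C6=C7 and the ring-fusion bond C5–C10, which opens both rings to an acyclic 12-carbon formyl enone; (3) its C9=C10 alkene, giving aldehyde 12 and vinyl ketone 17.
Enabling feature: ring B is a cyclohex-2-enone in which C6 and the C8 carbonyl are 1,5-related across C5–C10 and C6=C7 is the aldol-condensation alkene of C8, a Robinson retron whose Michael bond is also the only bond that closes ring A.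
Forward: west chain (epoxide → butenolide → dimethyl lactone → silyloxy aldehyde), east vinyl ketone, cross-metathesis, then rings A and B close in one operation; desilylation and angeloylation finish.
Stereochemistry: C3 from (S)-1,2-epoxyhex-5-ene, C4 by trans cuprate addition to the butenolide, C11 from methyl (R)-3-hydroxy-2-methylpropanoate; C5 and C10 arise in the key step under control of C3/C4, and both C5 epimers of the aldehyde converge through one enamine.

Key step: step 9

Remark: the carbon that becomes C5 is left unset on purpose from 9 to 18 (no descriptor in the SMILES), as is the sulfur-bearing carbon of 4–6, because steps 9 and 2 erase these centres.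

Step 1
Reactants: 1 (2S)-2-(but-3-en-1-yl)oxirane [(S)-1,2-epoxyhex-5-ene]; 2 (phenylsulfanyl)acetic acid
Product: 5 (5S)-5-(but-3-en-1-yl)-3-(phenylsulfanyl)oxolan-2-one, via dilithium dianion 3 (not isolated), via hydroxy acid 4 (not isolated)
Conditions: 2, LiN(i-Pr)2 (2.1 equiv), THF, −78 → 0 °C; 1, 0 → 23 °C; aq. HCl; then TsOH (cat.), toluene, 80 °C
Reagents that add atoms: none
Why: The carboxylate-enolate dianion 3 should open the terminal epoxide at its CH2 group by SN2 attack, so the epoxide CH (the later C3) keeps its configuration, and acid then closes hydroxy acid 4 to the γ-lactone (epoxide alkylation of a carboxylic acid dianion followed by lactonisation).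

Step 2
Reactants: 5 (5S)-5-(but-3-en-1-yl)-3-(phenylsulfanyl)oxolan-2-one
Product: 7 (5S)-5-(but-3-en-1-yl)furan-2(5H)-one, via sulfoxide 6 (not isolated)
Conditions: NaIO4, MeOH/H2O, 0 → 23 °C; then toluene, CaCO3, 110 °C
Reagents that add atoms: none
Why: NaIO4 should oxidise only the sulfide, and the sulfoxide then undergoes thermal syn-elimination toward the only β-hydrogens (the ring CH2) to give the butenolide without touching the ring stereocentre or the terminal alkene (sulfoxide pyrolysis).

Step 3
Reactants: 7 (5S)-5-(but-3-en-1-yl)furan-2(5H)-one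
Product: 9 (4R,5S)-5-(but-3-en-1-yl)-3,4-dimethyloxolan-2-one, via lithium enolate 8 (not isolated)
Conditions: Me2CuLi (from MeLi and CuI), Et2O, −78 °C; then MeI, DMPU, −78 → 0 °C
Reagents that add atoms: lithium dimethylcuprate [Li+].C[Cu-]C; iodomethane CI
Why: Conjugate addition of the cuprate should occur anti to the butenyl group and so set the later C4 methyl trans to it, and the enolate is methylated in the same flask (tandem conjugate addition–enolate alkylation), the configuration of the new α-carbon being irrelevant because step 9 resets it.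

Step 4
Reactants: 9 (4R,5S)-5-(but-3-en-1-yl)-3,4-dimethyloxolan-2-one
Product: 11 (3R,4S)-4-[(tert-butyldimethylsilyl)oxy]-N-methoxy-N,2,3-trimethyloct-7-enamide, via hydroxy amide 10 (not isolated)
Conditions: MeNH(OMe)·HCl, AlMe3, CH2Cl2, 0 → 23 °C; aqueous work-up; crude 10 at once with TBSOTf, 2,6-lutidine, CH2Cl2, −78 → 0 °C
Reagents that add atoms: N,O-dimethylhydroxylamine hydrochloride CNOC.Cl; tert-butyldimethylsilyl trifluoromethanesulfonate CC(C)(C)[Si](C)(C)OS(=O)(=O)C(F)(F)F
Why: The aluminium amide made from AlMe3 and the amine salt should open the lactone to the N-methoxy-N-methylamide, and immediate silylation of the freed secondary alcohol prevents relactonisation and installs the ether that later blocks oxa-Michael addition (lactone aminolysis then silyl protection, no stereocentre set).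

Step 5
Reactants: 11 (3R,4S)-4-[(tert-butyldimethylsilyl)oxy]-N-methoxy-N,2,3-trimethyloct-7-enamide
Product: 12 (3R,4S)-4-[(tert-butyldimethylsilyl)oxy]-2,3-dimethyloct-7-enal
Conditions: i-Bu2AlH, THF, −78 °C; aq. potassium sodium tartrate
Reagents that add atoms: none
Why: Hydride addition to the N-methoxy-N-methylamide gives a chelated tetrahedral aluminate that collapses to the aldehyde only on work-up, so over-reduction should be avoided (amide-to-aldehyde reduction, the α-centre being free to epimerise without consequence).

Step 6
Reactants: 13 methyl (2R)-3-hydroxy-2-methylpropanoate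
Product: 14 methyl (2S)-3-iodo-2-methylpropanoate
Conditions: I2, PPh3, imidazole, CH2Cl2, 0 → 23 °C
Reagents that add atoms: iodine (I2) II
Why: Appel-type iodination of the primary alcohol through the alkoxyphosphonium iodide leaves the stereocentre untouched (the descriptor changes from R to S only because CH2I outranks the ester).

Step 7
Reactants: 14 methyl (2S)-3-iodo-2-methylpropanoate; 15 prop-2-enoyl chloride (acryloyl chloride)
Product: 17 methyl (2R)-2-methyl-4-oxohex-5-enoate, via alkylzinc iodide 16 (not isolated)
Conditions: Zn dust (activated with BrCH2CH2Br and Me3SiCl), LiCl, THF, 25 °C; then 15, Pd(PPh3)4 (5 mol%), THF, 0 → 23 °C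
Reagents that add atoms: none
Why: Zinc inserts into the primary C–I bond to give the ester-chelated alkylzinc iodide 16, which should neither eliminate nor epimerise, and Pd-catalysed Negishi acylation with the acid chloride then gives the vinyl ketone with the stereocentre intact.

Step 8
Reactants: 12 (3R,4S)-4-[(tert-butyldimethylsilyl)oxy]-2,3-dimethyloct-7-enal; 17 methyl (2R)-2-methyl-4-oxohex-5-enoate
Product: 18 methyl (2R,5E,9S,10R)-9-[(tert-butyldimethylsilyl)oxy]-2,10,11-trimethyl-4,12-dioxododec-5-enoate
Conditions: 12 (1 equiv), 17 (1.5 equiv), second-generation Hoveyda–Grubbs catalyst (5 mol%), CH2Cl2, 40 °C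
Reagents that add atoms: none
Why: Olefin cross-metathesis between the unhindered terminal alkene of 12 and the electron-poor vinyl ketone, which does not homodimerise readily, should give the E-enone with loss of ethene while aldehyde, ester and silyl ether are tolerated.

Step 9
Reactants: 18 methyl (2R,5E,9S,10R)-9-[(tert-butyldimethylsilyl)oxy]-2,10,11-trimethyl-4,12-dioxododec-5-enoate
Product: 21 methyl (2R)-2-[(4aR,7S,8R,8aR)-7-[(tert-butyldimethylsilyl)oxy]-8,8a-dimethyl-3-oxo-3,4,4a,5,6,7,8,8a-octahydronaphthalen-2-yl]propanoate, via Michael adduct 19 (not isolated), via aldol 20 (not isolated)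
Conditions: pyrrolidine (0.3 equiv), AcOH (0.3 equiv), toluene (0.02 M), 23 → 60 °C
Reagents that add atoms: none
Why: Pyrrolidine condenses with the aldehyde of either C5 epimer of 18 to one trisubstituted enamine (C5=C6), whose C5 adds to C10 of the E-enone (6-exo-trig Michael closure of ring A, enolexo with respect to the enamine), and after hydrolysis the now non-enolisable C6 aldehyde of 19 is attacked by C7 of the C8 ketone (6-enolendo-exo-trig aldol closure of ring B), water being lost from 20 to give the C6=C7 enone. The closest known reaction type is the Robinson annulation of α-branched aldehydes with vinyl ketones through their enamines, here with the two partners tethered through C1–C4 as in amine-catalysed intramolecular Michael additions of formyl enones. C10 is set by the chair-like transition state of the ring A closure: the cis-related C3 silyloxy and C4 methyl groups cannot both be equatorial, the bulky silyloxy group should take the equatorial and the methyl the axial site (the other chair has a syn-axial clash between the silyloxy group and a C5 substituent), and the enone arm then lies equatorial to avoid a 1,3-diaxial contact with the C4 methyl, which puts H10 on the face of that methyl. C5 is set by the enamine face presented in this chair: the slim sp2 carbon C6 is expected to take the axial and the C5 methyl the equatorial site, which gives the cis ring fusion with both methyls and H10 on one face, and because the aldehyde α-centre is planar in the enamine the C5 epimer mixture is funnelled into this one configuration. The step needs this C5 facial selectivity (the trans-fused C5 epimer is the competing outcome), aldol closure through C7 and not C9, and an intact C11 centre; these are secured by the quaternary C5 of 19 (aldehyde only an acceptor, no way back to the enamine), the six- versus four-membered ring choice at the ketone, the buffered non-basic amine/acetic acid medium, and the silyl ether that blocks oxa-Michael addition of O3 to the enone.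

Step 10
Reactants: 21 methyl (2R)-2-[(4aR,7S,8R,8aR)-7-[(tert-butyldimethylsilyl)oxy]-8,8a-dimethyl-3-oxo-3,4,4a,5,6,7,8,8a-octahydronaphthalen-2-yl]propanoate
Product: 22 methyl (2R)-2-[(4aR,7S,8R,8aR)-7-hydroxy-8,8a-dimethyl-3-oxo-3,4,4a,5,6,7,8,8a-octahydronaphthalen-2-yl]propanoate
Conditions: HF·pyridine, pyridine, THF, 0 → 23 °C
Reagents that add atoms: none
Why: Fluoride should cleave the secondary silyl ether under mildly acidic conditions that leave the enone, the methyl ester and the C11 centre untouched (silyl ether deprotection).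

Step 11
Reactants: 22 methyl (2R)-2-[(4aR,7S,8R,8aR)-7-hydroxy-8,8a-dimethyl-3-oxo-3,4,4a,5,6,7,8,8a-octahydronaphthalen-2-yl]propanoate; 23 (2Z)-2-methylbut-2-enoic acid (angelic acid)
Product: 25 methyl (2R)-2-[(4aR,7S,8R,8aR)-8,8a-dimethyl-7-{[(2Z)-2-methylbut-2-enoyl]oxy}-3-oxo-3,4,4a,5,6,7,8,8a-octahydronaphthalen-2-yl]propanoate (CNP0323033.1), via mixed anhydride 24 (not isolated)
Conditions: 23, 2,4,6-trichlorobenzoyl chloride, Et3N, toluene, 23 °C; then 22, toluene, 80 °C
Reagents that add atoms: none
Why: Acylation by the preformed mixed anhydride without a nucleophilic catalyst (Yamaguchi esterification) should transfer the angeloyl group with its Z geometry intact and with retention at C3, since only the O–H bond reacts.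

Compound list
1 | (2S)-2-(but-3-en-1-yl)oxirane | C=CCC[C@H]1CO1 | starting material
2 | (phenylsulfanyl)acetic acid | OC(=O)CSc1ccccc1 | starting material
3 | dilithium dianion of (phenylsulfanyl)acetic acid | [Li+].[Li+].[O-]C([O-])=CSc1ccccc1 | intermediate
4 | (4S)-4-hydroxy-2-(phenylsulfanyl)oct-7-enoic acid (mixture at C-2) | C=CCC[C@H](O)CC(Sc1ccccc1)C(=O)O | intermediate
5 | (5S)-5-(but-3-en-1-yl)-3-(phenylsulfanyl)oxolan-2-one (mixture at C-3) | C=CCC[C@@H]1OC(=O)C(Sc2ccccc2)C1 | intermediate
6 | (5S)-5-(but-3-en-1-yl)-3-(phenylsulfinyl)oxolan-2-one (mixture at C-3 and S) | C=CCC[C@@H]1OC(=O)C(S(=O)c2ccccc2)C1 | intermediate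
7 | (5S)-5-(but-3-en-1-yl)furan-2(5H)-one | C=CCC[C@@H]1OC(=O)C=C1 | intermediate
8 | lithium (4R,5S)-5-(but-3-en-1-yl)-4-methyl-4,5-dihydrofuran-2-olate | C=CCC[C@@H]1OC([O-])=C[C@H]1C.[Li+] | intermediate
9 | (4R,5S)-5-(but-3-en-1-yl)-3,4-dimethyloxolan-2-one (mixture at C-3) | C=CCC[C@@H]1OC(=O)C(C)[C@H]1C | intermediate
10 | (3R,4S)-4-hydroxy-N-methoxy-N,2,3-trimethyloct-7-enamide (mixture at C-2) | CON(C)C(=O)C(C)[C@@H](C)[C@@H](O)CCC=C | intermediate
11 | (3R,4S)-4-[(tert-butyldimethylsilyl)oxy]-N-methoxy-N,2,3-trimethyloct-7-enamide (mixture at C-2) | CON(C)C(=O)C(C)[C@@H](C)[C@@H](O[Si](C)(C)C(C)(C)C)CCC=C | intermediate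
12 | (3R,4S)-4-[(tert-butyldimethylsilyl)oxy]-2,3-dimethyloct-7-enal (mixture at C-2) | O=CC(C)[C@@H](C)[C@@H](O[Si](C)(C)C(C)(C)C)CCC=C | intermediate
13 | methyl (2R)-3-hydroxy-2-methylpropanoate | OC[C@@H](C)C(=O)OC | starting material
14 | methyl (2S)-3-iodo-2-methylpropanoate | IC[C@@H](C)C(=O)OC | intermediate
15 | prop-2-enoyl chloride | C=CC(=O)Cl | starting material
16 | [(2S)-3-methoxy-2-methyl-3-oxopropyl]zinc iodide | I[Zn]C[C@@H](C)C(=O)OC | intermediate
17 | methyl (2R)-2-methyl-4-oxohex-5-enoate | C=CC(=O)C[C@@H](C)C(=O)OC | intermediate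
18 | methyl (2R,5E,9S,10R)-9-[(tert-butyldimethylsilyl)oxy]-2,10,11-trimethyl-4,12-dioxododec-5-enoate (mixture at C-11) | O=CC(C)[C@@H](C)[C@@H](O[Si](C)(C)C(C)(C)C)CC/C=C/C(=O)C[C@@H](C)C(=O)OC | intermediate
19 | methyl (2R)-5-[(1R,2S,3R,4S)-4-[(tert-butyldimethylsilyl)oxy]-2-formyl-2,3-dimethylcyclohexyl]-2-methyl-4-oxopentanoate | O=C[C@]1(C)[C@@H](C)[C@@H](O[Si](C)(C)C(C)(C)C)CC[C@@H]1CC(=O)C[C@@H](C)C(=O)OC | intermediate
20 | methyl (2R)-2-[(4aR,7S,8R,8aS)-7-[(tert-butyldimethylsilyl)oxy]-1-hydroxy-8,8a-dimethyl-3-oxodecahydronaphthalen-2-yl]propanoate (mixture at C-1 and C-2 of the ring) | COC(=O)[C@H](C)C1C(O)[C@]2(C)[C@@H](C)[C@@H](O[Si](C)(C)C(C)(C)C)CC[C@@H]2CC1=O | intermediate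
21 | methyl (2R)-2-[(4aR,7S,8R,8aR)-7-[(tert-butyldimethylsilyl)oxy]-8,8a-dimethyl-3-oxo-3,4,4a,5,6,7,8,8a-octahydronaphthalen-2-yl]propanoate | COC(=O)[C@H](C)C1=C[C@]2(C)[C@@H](C)[C@@H](O[Si](C)(C)C(C)(C)C)CC[C@@H]2CC1=O | intermediate
22 | methyl (2R)-2-[(4aR,7S,8R,8aR)-7-hydroxy-8,8a-dimethyl-3-oxo-3,4,4a,5,6,7,8,8a-octahydronaphthalen-2-yl]propanoate | COC(=O)[C@H](C)C1=C[C@]2(C)[C@@H](C)[C@@H](O)CC[C@@H]2CC1=O | intermediate
23 | (2Z)-2-methylbut-2-enoic acid (angelic acid) | C/C=C(/C)C(=O)O | starting material
24 | (2Z)-2-methylbut-2-enoic 2,4,6-trichlorobenzoic anhydride | C/C=C(/C)C(=O)OC(=O)c1c(Cl)cc(Cl)cc1Cl | intermediate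
25 | methyl (2R)-2-[(4aR,7S,8R,8aR)-8,8a-dimethyl-7-{[(2Z)-2-methylbut-2-enoyl]oxy}-3-oxo-3,4,4a,5,6,7,8,8a-octahydronaphthalen-2-yl]propanoate (3β-angeloyloxy-8-oxo-10βH-eremophil-6-en-12-oic acid methyl ester, 11R) | C/C=C(/C)C(=O)O[C@H]1CC[C@@H]2CC(=O)C([C@@H](C)C(=O)OC)=C[C@]2(C)[C@H]1C | target

Total steps: 11. Longest linear sequence: 9 steps (steps 1–5 and 8–11, from 1).

Steps most likely to fail

Step 9. The enamine may add through its other face (C5 methyl axial in the chair), which would lead to the trans-fused C5 epimer. Slow enamine formation from the hindered aldehyde may also let γ-deprotonation and migration of the enone double bond compete. The fallback sets out from 18 and returns at 21: the two bond formations are separated and the first is placed under reagent control. 18 would be treated with a chiral primary amine salt (9-amino-9-deoxy-epi-quinine bis-trifluoroacetate or its quinidine-derived pseudo-enantiomer, whichever is matched with the substrate bias; toluene, 0 °C), a catalyst type known for enamine Michael additions of α-branched aldehydes to enones, and the Michael adduct 19 would be isolated. Ring B would then be closed in a separate aldol condensation with dibenzylammonium trifluoroacetate (benzene, 50 °C) to give 21. This fallback makes no compound outside the list (F0).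

Step 7. The alkylzinc reagent may add in a conjugate sense to the vinyl ketone as it forms, or the vinyl ketone may polymerise under the coupling conditions. The fallback sets out from 14 (through 16) and returns at 17: 16 would be coupled under the same Pd(PPh3)4 catalysis with 3-chloropropanoyl chloride to give the masked enone methyl (2R)-6-chloro-2-methyl-4-oxohexanoate F1, which is inert to the organozinc. Et3N (CH2Cl2, 0 °C) would then eliminate HCl to release 17 directly before the metathesis.

Step 4. The α,β-disubstituted lactone may open incompletely, and hydroxy amide 10 may re-close to 9 before it is silylated. The fallback sets out from 9 and returns at 12. LiAlH4 (THF, 0 °C) would reduce 9 to (3R,4S)-2,3-dimethyloct-7-ene-1,4-diol F2, which cannot relactonise. TBSOTf and 2,6-lutidine would give (3R,4S)-1,4-bis[(tert-butyldimethylsilyl)oxy]-2,3-dimethyloct-7-ene F3. HF·pyridine in pyridine/THF at 0 °C would remove the primary silyl group selectively to give (3R,4S)-4-[(tert-butyldimethylsilyl)oxy]-2,3-dimethyloct-7-en-1-ol F4, and Dess–Martin periodinane would then give 12.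

Further compounds
F0 | step 9 | none | none
F1 | step 7 | methyl (2R)-6-chloro-2-methyl-4-oxohexanoate | ClCCC(=O)C[C@@H](C)C(=O)OC
F2 | step 4 | (3R,4S)-2,3-dimethyloct-7-ene-1,4-diol (mixture at C-2) | OCC(C)[C@@H](C)[C@@H](O)CCC=C
F3 | step 4 | (3R,4S)-1,4-bis[(tert-butyldimethylsilyl)oxy]-2,3-dimethyloct-7-ene (mixture at C-2) | CC(C)(C)[Si](C)(C)OCC(C)[C@@H](C)[C@@H](O[Si](C)(C)C(C)(C)C)CCC=C
F4 | step 4 | (3R,4S)-4-[(tert-butyldimethylsilyl)oxy]-2,3-dimethyloct-7-en-1-ol (mixture at C-2) | OCC(C)[C@@H](C)[C@@H](O[Si](C)(C)C(C)(C)C)CCC=C
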